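Late in the gamma run, at 2.50 h, L had reached 26 % of the Q charged and Z stood at 46 %. From that I had to decide how much X to charge for a flask read at 5.0 h, if I wanted to find Z or L there.

| flask | Q | X | remark | time |
|---|---|---|---|---|
| beta | 0.20 M | 7.7 mM | run made earlier |  |
| epsilon | 0.20 M | 17 mM | run made earlier |  |
| gamma | 0.20 M | 24 mM | run made earlier |  |
| green | 0.20 M | 10 mM |  | 5.0 h |
| amber | 0.20 M | 30 mM |  | 5.0 h |

| run | time / h | L / % | E / % | Q / % | Z / % |
|---|---|---|---|---|---|
| beta | 0.500 | 0 | 32 | 64 | 7 |
| beta | 1.00 | 0 | 45 | 41 | 11 |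
| beta | 1.50 | 2 | 49 | 31 | 21 |
| beta | 2.00 | 1 | 47 | 17 | 32 |
| beta | 2.50 | 9 | 43 | 13 | 39 |
| epsilon | 0.500 | 0 | 26 | 66 | 3 |
| epsilon | 1.00 | 1 | 36 | 42 | 19 |
| epsilon | 1.50 | 6 | 35 | 29 | 36 |
| epsilon | 2.00 | 9 | 28 | 17 | 46 |
| epsilon | 2.50 | 15 | 21 | 8 | 53 |
| gamma | 0.500 | 0 | 22 | 65 | 11 |
| gamma | 1.00 | 6 | 28 | 42 | 25 |
| gamma | 1.50 | 8 | 23 | 26 | 42 |
| gamma | 2.00 | 21 | 17 | 17 | 45 |
| gamma | 2.50 | 26 | 13 | 9 | 46 |

(standard deviation of a reading: 2 percentage points)

- which of these there is most of at the end, counted by the Q in it, green (Z / E / Q / L)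
- which of these there is most of at the end, counted by the Q in it, amber (Z / E / Q / L)
- final amount of the leader among these, as a percentage of the Q charged, in green
- final amount of the leader among these, as a percentage of the Q charged, in amber

- steps thought possible: X + Z -> X + L; X + E -> X + Z; Q -> E

X stands on both sides of its steps, so I treated the loss of Z to L as pseudo-first-order, like a substrate turned over by a fixed charge of enzyme, with a constant proportional to X. The area under the gamma Z curve up to the last reading, with Z as a fraction of the charge, reads 0.730 h. The constant is L divided by that area, and ln(2) over the constant gives 1.95 h at 24 mM of X. This is the Z half-life, a reading that I scaled inversely with X to count half-lives in a run: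

| Flask | X | Z half-life | Half-lives in the run |
|---|---|---|---|
| green | 10 mM | 4.67 h | 1.07 |
| amber | 30 mM | 1.56 h | 3.21 |

Z forms as Q and E pass on, so I took these counts, which run from the start, as generous. Since amber's count is larger than green's, I decided to keep both charges, green for Z and amber for L.

The forecast, using “L divided by the time integral of Z”, named Z in green at 59 % (54 % to 64 %) and L in amber at 72 % (65 % to 79 %).

The flasks gave Z at 58.3 % in green and L at 73.9 % in amber, both inside the forecast's ranges.

    X + Z → X + L (k = 15.0 L mol⁻¹ h⁻¹)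
    X + E → X + Z (k = 60.0 L mol⁻¹ h⁻¹)
    Q → E (k = 0.890 h⁻¹)

X still stood at 100 % of its charge at the end of amber, where 3.21 counted half-lives went with Z down to 23.8 %. A neighbour of amber charged with 0.012 M of X has a Z half-life of 3.89 h by the same scaling, which makes 1.28 half-lives in the run. That neighbour flask ended with 55.1 % of Z against 35.6 % of L.

(All runs stem from a simulated flask for an exercise; the scatter is artificial.)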